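The numbers in the tables stem from a simulated flask with constants of no real substance, noise included.

Leftover substrate limits how far the product's excess can go. In a racemic charge without exchange (a plain kinetic resolution), the lead of left-handed product over right-handed product equals the lead of right-handed substrate over left-handed substrate, and that lead cannot exceed the leftover itself. So without exchange the excess stays below leftover divided by product.

- north: left-handed substrate 0.33 M; right-handed substrate 0.33 M; partner 0.66 M; racemization catalyst 3.3 mM; the very flask that is asked about, followed so far
- flask: left-handed substrate 0.33 M; partner 0.660 M; racemization catalyst 3.3 mM; right-handed substrate 0.33 M; time 3.0 d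

- north (time / h: left-handed product / %, right-handed product / %): 0.333: 1, 1; 0.833: 9, 5; 1.50: 13, 7; 2.50: 18, 10; 4.00: 26, 15; 5.00: 24, 20; 6.00: 33, 21

(standard deviation of a reading: 1.5 percentage points)

* left-handed product and right-handed product together, in percent of the left-handed substrate and right-handed substrate charged together, at 3.0 d
* excess of left-handed product over right-handed product in the product at 3.0 d
* whether the exchange between left-handed substrate and right-handed substrate keeps pace with the reaction: how far the product's excess at 3.0 d gets from its value without exchange to its value with instant exchange (above 80% keeps pace, below 20% hardly takes part, else lags behind)

Partner matches the two substrates together, so I take product over leftover, u, as growing in proportion to time. That treats the two hands as one substrate. The last north reading, at 6.00 h, gives: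

u = 1.17

At 3.0 d: u = 14.1, so y ≈ 93.4%

Ceiling = 7.10%

This 7.10% is the leftover ceiling, the limit on the excess without exchange.

Now the question turned round: what would keeping pace require? Instant exchange holds the substrates equal and the excess steady, and the last reading puts that excess near 22.2%. Keeping pace then asks for at least 17.8%, which is above the ceiling. The readings' excess falls from 28.6% at 2.50 h to 22.2%, though with a scatter of 1.5 percentage points per reading this is a hint. On that hint my reckoning commits to an excess below 17.8%, which is short of keeping pace, and it sets no lower bound.

The forecast gives 91%, 8% and "hardly takes part", saying “I expect little exchange, allowing a small contribution”.

The flask gives 91.9% and 10.9%, and the exchange lags behind, at 25% of the way.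

    partner + left-handed substrate → left-handed product (k = 0.00550 /M/min)
    partner + right-handed substrate → right-handed product (k = 0.00320 /M/min)
    left-handed substrate + racemization catalyst ⇌ right-handed substrate + racemization catalyst, rate k3*[racemization catalyst]*[left-handed substrate] forward; the back reaction follows from the equilibrium constant (k = 0.110 /M/min)
    racemization catalyst ⇌ dormant form (K = 8.40, k = 1.80 × 10⁻⁴ /min)
    partner + racemization catalyst → spent catalyst (k = 0.00140 /M/min)

The flask's excess of 10.9% stands above the ceiling 7.10%, and above the 8.81% reckoned from the yield found, so the hands have exchanged. At 0.181 d the flask uses left-handed substrate 7.2 times as fast in reaction as in forward exchange, and at 3.00 d the exchange relaxes with a half-life of 3.21 d, longer than the run. With 1.7 M of partner, the neighbour flask's leftover ceiling is 0%, yet its excess is 1.89%.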